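**Strategy.** Everything rests on cutting the bond between C6, the quaternary carbon next to ring oxygen O1 of the 1,2-dioxane, and the vinylic CH of the side chain. Because C6 is a peroxyketal-type carbon, a 6-methoxy-1,2-dioxane can be ionised to a ring peroxycarbenium ion; both C6 epimers give the same cation, and an (E)-alkenylsilane adds to it axially, setting C6 and delivering the trisubstituted alkene with retention in one stereoconvergent operation. The two partners, a 6-ethyl-6-methoxy-1,2-dioxane-3-acetate and a dienyl silane, both descend from one alkynol, (2R)-2-ethylpent-4-yn-1-ol, since the ring C4 and side-chain stereocentres are homologous.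

Key step: step 13

Remark: compounds 13 and 14 are carried as mixtures of both C6 epimers (their SMILES leave C6 undefined), because step 13 erases and resets this centre.

**Step 1**
Reactants: 1 (4S)-4-benzyl-1,3-oxazolidin-2-one; 2 butanoyl chloride
Product: 3 (4S)-4-benzyl-3-butanoyl-1,3-oxazolidin-2-one
Conditions: n-BuLi, THF, −78 °C; then 2, −78 → 0 °C
Reagents that add atoms: none
Why: N-acylation of the lithiated oxazolidinone by the acid chloride is the standard entry to an Evans imide and touches no stereocentre.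

**Step 2**
Reactants: 3 (4S)-4-benzyl-3-butanoyl-1,3-oxazolidin-2-one; 4 3-bromoprop-1-yne
Product: 5 (4S)-4-benzyl-3-[(2R)-2-ethylpent-4-ynoyl]-1,3-oxazolidin-2-one
Conditions: NaN(SiMe3)2, THF, −78 °C; then 4, −78 → −40 °C
Reagents that add atoms: none
Why: Evans asymmetric alkylation, in which the chelated Z sodium enolate is alkylated on the face opposite the benzyl group, sets the 2R centre that becomes both ring C4 and the side-chain ethyl-bearing carbon.

**Step 3**
Reactants: 5 (4S)-4-benzyl-3-[(2R)-2-ethylpent-4-ynoyl]-1,3-oxazolidin-2-one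
Product: 6 (2R)-2-ethylpent-4-yn-1-ol
Conditions: LiBH4, MeOH (1 equiv), Et2O, 0 °C
Reagents that add atoms: none
Why: Reductive cleavage of the imide by LiBH4 should give the primary alcohol without touching the α-stereocentre and return the auxiliary for reuse.

**Step 4**
Reactants: 6 (2R)-2-ethylpent-4-yn-1-ol; 7 ethylmagnesium bromide
Product: 9 (2R)-2-ethyl-4-methylidenehexan-1-ol, via alkenylcopper alkoxide 8 (not isolated)
Conditions: EtMgBr (1 equiv), Et2O, −20 °C; then EtCu·MgBr2 (from EtMgBr, CuBr·SMe2, Et2O/Me2S, −45 °C), −25 °C; aq. NH4Cl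
Reagents that add atoms: none
Why: Carbocupration of a terminal alkyne by an alkylcopper–MgBr2 reagent adds ethyl to the internal carbon and copper to the terminus in a syn fashion once the hydroxyl is masked as its magnesium alkoxide, and protonolysis of the alkenylcopper leaves the 2-ethylallyl unit.

**Step 5**
Reactants: 9 (2R)-2-ethyl-4-methylidenehexan-1-ol; 10 methyl 2-(triphenyl-λ5-phosphanylidene)acetate
Product: 12 methyl (2E,4R)-4-ethyl-6-methylideneoct-2-enoate, via aldehyde 11 (not isolated)
Conditions: Dess–Martin periodinane, NaHCO3, CH2Cl2, 0 °C → rt; then 10, rt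
Reagents that add atoms: none
Why: Dess–Martin oxidation followed in the same flask by a stabilised Wittig reaction should give the E enoate, and the base-free conditions should preserve the α-stereocentre of aldehyde 11.

**Step 6**
Reactants: 12 methyl (2E,4R)-4-ethyl-6-methylideneoct-2-enoate
Product: 13 methyl (2E,4R)-4-ethyl-6-hydroperoxy-6-methoxyoct-2-enoate (both C6 epimers)
Conditions: O3 (1 equiv, Sudan Red 7B end point), CH2Cl2/MeOH, −78 °C
Reagents that add atoms: ozone, [O-][O+]=O; methanol, CO
Why: Ozonolysis in methanol should attack the electron-rich 1,1-disubstituted alkene far faster than the enoate, and the ketone O-oxide released together with formaldehyde is trapped by methanol as the α-methoxy hydroperoxide.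

**Step 7**
Reactants: 13 methyl (2E,4R)-4-ethyl-6-hydroperoxy-6-methoxyoct-2-enoate (both C6 epimers)
Product: 14 methyl 2-[(3S,4R)-4,6-diethyl-6-methoxy-1,2-dioxan-3-yl]acetate (both C6 epimers)
Conditions: Et2NH (0.5 equiv), CF3CH2OH, rt
Reagents that add atoms: none
Why: Amine-mediated intramolecular oxa-Michael addition (6-exo-trig) of the hydroperoxide to the enoate closes the 1,2-dioxane, and a chair transition state with the C4 ethyl group and the enoate arm both equatorial (an axial C4 ethyl would clash with the axial C6 substituent) should give the 3,4-trans isomer, 3S.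

**Step 8**
Reactants: 6 (2R)-2-ethylpent-4-yn-1-ol; 15 1-phenyl-1H-tetrazole-5-thiol
Product: 16 5-{[(2R)-2-ethylpent-4-yn-1-yl]sulfanyl}-1-phenyl-1H-tetrazole
Conditions: PPh3, DIAD, THF, 0 °C → rt
Reagents that add atoms: none
Why: Mitsunobu thioetherification of the primary alcohol with the acidic tetrazole thiol does not involve the neighbouring stereocentre.

**Step 9**
Reactants: 16 5-{[(2R)-2-ethylpent-4-yn-1-yl]sulfanyl}-1-phenyl-1H-tetrazole
Product: 17 5-{[(2R)-2-ethylpent-4-yn-1-yl]sulfonyl}-1-phenyl-1H-tetrazole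
Conditions: (NH4)6Mo7O24·4H2O (cat.), 30% H2O2, EtOH, 0 °C → rt
Reagents that add atoms: hydrogen peroxide, OO
Why: Molybdate-catalysed oxidation with H2O2 takes the sulfide to the sulfone and leaves the terminal alkyne alone.

**Step 10**
Reactants: 17 5-{[(2R)-2-ethylpent-4-yn-1-yl]sulfonyl}-1-phenyl-1H-tetrazole; 18 propanal
Product: 19 (4R,5E)-4-ethyloct-5-en-1-yne
Conditions: KN(SiMe3)2, DME, −60 °C; then 18, −60 °C → rt
Reagents that add atoms: none
Why: Julia–Kocienski olefination, in which the metalated phenyltetrazolyl sulfone (its CH2 is more acidic than the alkyne CH) adds to propanal and Smiles rearrangement with loss of SO2 follows, should give the E alkene.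

**Step 11**
Reactants: 19 (4R,5E)-4-ethyloct-5-en-1-yne; 7 ethylmagnesium bromide
Product: 21 (1E,4R,5E)-2,4-diethyl-1-iodoocta-1,5-diene, via alkenylcopper 20 (not isolated)
Conditions: EtMgBr, CuBr·SMe2, Et2O/Me2S, −45 °C; 19, −25 °C; then I2, THF, −40 → 0 °C
Reagents that add atoms: iodine, II
Why: Syn carbocupration of the terminal alkyne puts ethyl on the internal carbon and copper cis to it on the terminus, and iodinolysis replaces copper with retention to give the E iodide.

**Step 12**
Reactants: 21 (1E,4R,5E)-2,4-diethyl-1-iodoocta-1,5-diene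
Product: 23 [(1E,4R,5E)-2,4-diethylocta-1,5-dien-1-yl]trimethylsilane, via alkenyllithium 22 (not isolated)
Conditions: t-BuLi (2.1 equiv), Et2O, −78 °C; then Me3SiCl, −78 °C → rt
Reagents that add atoms: chlorotrimethylsilane, C[Si](C)(C)Cl
Why: Lithium–iodine exchange and silylation of the alkenyllithium both proceed with retention of alkene geometry.

**Step 13**
Reactants: 14 methyl 2-[(3S,4R)-4,6-diethyl-6-methoxy-1,2-dioxan-3-yl]acetate (both C6 epimers); 23 [(1E,4R,5E)-2,4-diethylocta-1,5-dien-1-yl]trimethylsilane
Product: 25 methyl 2-[(3S,4R,6S)-6-[(1E,4R,5E)-2,4-diethylocta-1,5-dien-1-yl]-4,6-diethyl-1,2-dioxan-3-yl]acetate, via peroxycarbenium ion 24 (not isolated)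
Conditions: SnCl4 (1.1 equiv), 23 (1.5 equiv), 2,6-di-tert-butyl-4-methylpyridine (0.2 equiv), CH2Cl2, −78 → −40 °C; cold aq. NaHCO3
Reagents that add atoms: none
Why: Proposed new method: SnCl4 removes the exocyclic methoxide from either C6 epimer of 14 to give the same planar ring peroxycarbenium ion 24 (C6=O1+), which is attacked by the silicon-bearing carbon of 23; the resulting tertiary, β-silyl-stabilised cation loses Me3Si+ before bond rotation, so the ring replaces silicon with retention of the E geometry (ipso substitution). The closest known reactions are the Lewis acid substitution of acyclic and cyclic peroxyketals by allylsilanes and silyl enol ethers through peroxycarbenium ions and the ipso substitution of vinylsilanes by oxocarbenium ions; their combination on a 1,2-dioxane is the untested part. No ring is closed, since the dioxane ring is carried through intact. The new stereocentre C6 is set by the cation itself: in its half-chair the trans C3 acetate arm and C4 ethyl group are both pseudoequatorial, and stereoelectronically preferred axial attack through a chair-like transition state places the alkenyl group axial and the C6 ethyl equatorial, which is 6S (alkenyl cis to the C3 arm). The step needs ionisation of C6–OMe in preference to C6–O1 (ring opening is reversible and only the cyclic cation leads on), attack by the 2,2-dialkylvinylsilane terminus in preference to the 1,2-disubstituted alkene of 23 (only the former gives a tertiary β-silyl cation), and survival of the O–O bond, which the low temperature and the hindered base against protodesilylation are meant to secure.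

**Step 14**
Reactants: 25 methyl 2-[(3S,4R,6S)-6-[(1E,4R,5E)-2,4-diethylocta-1,5-dien-1-yl]-4,6-diethyl-1,2-dioxan-3-yl]acetate
Product: 26 2-[(3S,4R,6S)-6-[(1E,4R,5E)-2,4-diethylocta-1,5-dien-1-yl]-4,6-diethyl-1,2-dioxan-3-yl]acetic acid
Conditions: LiOH·H2O, THF/H2O, 0 °C → rt; then cold dilute HCl to pH 3
Reagents that add atoms: lithium hydroxide, [Li+].[OH-]
Why: Saponification of the methyl ester at low temperature should spare the dialkyl peroxide and the C3 centre, because the carboxylate formed resists the α-deprotonation that would open the ring by retro-Michael reaction.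

**Compound list**
1 | (4S)-4-benzyl-1,3-oxazolidin-2-one | O=C1N[C@@H](Cc2ccccc2)CO1 | starting material
2 | butanoyl chloride | CCCC(=O)Cl | starting material
3 | (4S)-4-benzyl-3-butanoyl-1,3-oxazolidin-2-one | CCCC(=O)N1[C@@H](Cc2ccccc2)COC1=O | intermediate
4 | 3-bromoprop-1-yne | C#CCBr | starting material
5 | (4S)-4-benzyl-3-[(2R)-2-ethylpent-4-ynoyl]-1,3-oxazolidin-2-one | C#CC[C@@H](CC)C(=O)N1[C@@H](Cc2ccccc2)COC1=O | intermediate
6 | (2R)-2-ethylpent-4-yn-1-ol | C#CC[C@@H](CC)CO | intermediate
7 | ethylmagnesium bromide | CC[Mg]Br | starting material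
8 | alkenylcopper alkoxide (copper on the terminal alkene carbon, cis to the new ethyl group; alcohol as its OMgBr salt) | [Cu]/C=C(\CC)C[C@@H](CC)CO[Mg]Br | intermediate (not isolated)
9 | (2R)-2-ethyl-4-methylidenehexan-1-ol | C=C(CC)C[C@@H](CC)CO | intermediate
10 | methyl 2-(triphenyl-λ5-phosphanylidene)acetate | COC(=O)C=P(c1ccccc1)(c1ccccc1)c1ccccc1 | starting material
11 | (2R)-2-ethyl-4-methylidenehexanal | C=C(CC)C[C@@H](CC)C=O | intermediate (not isolated)
12 | methyl (2E,4R)-4-ethyl-6-methylideneoct-2-enoate | C=C(CC)C[C@@H](CC)/C=C/C(=O)OC | intermediate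
13 | methyl (2E,4R)-4-ethyl-6-hydroperoxy-6-methoxyoct-2-enoate, both C6 epimers | CCC(OC)(OO)C[C@@H](CC)/C=C/C(=O)OC | intermediate
14 | methyl 2-[(3S,4R)-4,6-diethyl-6-methoxy-1,2-dioxan-3-yl]acetate, both C6 epimers | CCC1(OC)C[C@@H](CC)[C@H](CC(=O)OC)OO1 | intermediate
15 | 1-phenyl-1H-tetrazole-5-thiol | Sc1nnnn1-c1ccccc1 | starting material
16 | 5-{[(2R)-2-ethylpent-4-yn-1-yl]sulfanyl}-1-phenyl-1H-tetrazole | C#CC[C@@H](CC)CSc1nnnn1-c1ccccc1 | intermediate
17 | 5-{[(2R)-2-ethylpent-4-yn-1-yl]sulfonyl}-1-phenyl-1H-tetrazole | C#CC[C@@H](CC)CS(=O)(=O)c1nnnn1-c1ccccc1 | intermediate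
18 | propanal | CCC=O | starting material
19 | (4R,5E)-4-ethyloct-5-en-1-yne | C#CC[C@@H](CC)/C=C/CC | intermediate
20 | [(1E,4R,5E)-2,4-diethylocta-1,5-dien-1-yl]copper | [Cu]/C=C(\CC)C[C@@H](CC)/C=C/CC | intermediate (not isolated)
21 | (1E,4R,5E)-2,4-diethyl-1-iodoocta-1,5-diene | I/C=C(\CC)C[C@@H](CC)/C=C/CC | intermediate
22 | [(1E,4R,5E)-2,4-diethylocta-1,5-dien-1-yl]lithium | [Li]/C=C(\CC)C[C@@H](CC)/C=C/CC | intermediate (not isolated)
23 | [(1E,4R,5E)-2,4-diethylocta-1,5-dien-1-yl]trimethylsilane | C[Si](C)(C)/C=C(\CC)C[C@@H](CC)/C=C/CC | intermediate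
24 | ring peroxycarbenium ion (C6=O1+ of the 1,2-dioxane, C3 and C4 as in 14) | CCC1=[O+]O[C@@H](CC(=O)OC)[C@H](CC)C1 | intermediate (not isolated)
25 | methyl 2-[(3S,4R,6S)-6-[(1E,4R,5E)-2,4-diethylocta-1,5-dien-1-yl]-4,6-diethyl-1,2-dioxan-3-yl]acetate | CC/C=C/[C@H](CC)C/C(=C/[C@]1(CC)C[C@@H](CC)[C@H](CC(=O)OC)OO1)CC | intermediate
26 | 2-[(3S,4R,6S)-6-[(1E,4R,5E)-2,4-diethylocta-1,5-dien-1-yl]-4,6-diethyl-1,2-dioxan-3-yl]acetic acid | CC/C=C/[C@H](CC)C/C(=C/[C@]1(CC)C[C@@H](CC)[C@H](CC(=O)O)OO1)CC | target

**Count.** Total steps: 14. Longest linear sequence: 10 steps (1, 2, 3, 8, 9, 10, 11, 12, 13, 14).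

**Steps most likely to fail**

Step 13 (proposed new method). The trisubstituted vinylsilane may add too slowly to the hindered, ketone-derived cation, so that heterolytic O–O fragmentation, ring opening or protodesilylation of the silane takes over; axial selectivity may also erode. The fallback joins the same two carbons by known reactions and sets out from 12 and 21. Ozonolysis of 12 in CH2Cl2 with Me2S work-up should give methyl (2E,4R)-4-ethyl-6-oxooct-2-enoate F1. Iodide 21 is converted by t-BuLi into alkenyllithium 22 and by CeCl3 into [(1E,4R,5E)-2,4-diethylocta-1,5-dien-1-yl]cerium dichloride F2, which should add to the ketone of F1 at −78 °C in preference to the enoate and give methyl (2E,4R,7E,10R,11E)-4,6,8,10-tetraethyl-6-hydroxytetradeca-2,7,11-trienoate F3 as both C6 epimers. Acid-catalysed perhydrolysis (50% H2O2, cat. H2SO4, 0 °C) should give methyl (2E,4R,7E,10R,11E)-4,6,8,10-tetraethyl-6-hydroperoxytetradeca-2,7,11-trienoate F4; transposed hydroperoxide cannot close a six-membered ring and is removed. Cyclisation with Et2NH in CF3CH2OH, as in step 7, then comes back to the route at 25, which has to be separated from methyl 2-[(3S,4R,6R)-6-[(1E,4R,5E)-2,4-diethylocta-1,5-dien-1-yl]-4,6-diethyl-1,2-dioxan-3-yl]acetate F5, because this path does not control C6.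

Step 4. Carbocupration may stall on the aggregated magnesium alkoxide, or alkoxide coordination may erode the regiochemistry of ethyl delivery. The fallback sets out from 3. Alkylation of its sodium enolate with 2,3-dibromoprop-1-ene should give (4S)-4-benzyl-3-[(2R)-4-bromo-2-ethylpent-4-enoyl]-1,3-oxazolidin-2-one F6. LiBH4 reduction gives (2R)-4-bromo-2-ethylpent-4-en-1-ol F7. Kumada coupling of the alkenyl bromide with EtMgBr (2.2 equiv) under Fe(acac)3 catalysis in THF/NMP at 0 °C comes back to the route at 9.

Step 7. Facial selectivity of the peroxide-forming conjugate addition may be poor, so that the 3,4-cis dioxane forms alongside the trans isomer. The fallback changes the control element to alkene geometry and sets out from 9. Dess–Martin oxidation gives aldehyde 11, which is isolated crude. Still–Gennari olefination with methyl bis(2,2,2-trifluoroethyl)phosphonoacetate, KN(SiMe3)2 and 18-crown-6 in THF at −78 °C should give methyl (2Z,4R)-4-ethyl-6-methylideneoct-2-enoate F8. Ozonolysis in CH2Cl2/MeOH gives methyl (2Z,4R)-4-ethyl-6-hydroperoxy-6-methoxyoct-2-enoate F9 as both C6 epimers. In its Et2NH/CF3CH2OH cyclisation, allylic 1,3-strain of the Z ester holds the C4 hydrogen in the alkene plane, so the tethered hydroperoxide must add anti to the C4 ethyl group; this comes back to the route at 14.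

**Further compounds**
F1 | step 13 | methyl (2E,4R)-4-ethyl-6-oxooct-2-enoate | CCC(=O)C[C@@H](CC)/C=C/C(=O)OC
F2 | step 13 | [(1E,4R,5E)-2,4-diethylocta-1,5-dien-1-yl]cerium dichloride | Cl[Ce](Cl)/C=C(\CC)C[C@@H](CC)/C=C/CC
F3 | step 13 | methyl (2E,4R,7E,10R,11E)-4,6,8,10-tetraethyl-6-hydroxytetradeca-2,7,11-trienoate, both C6 epimers | CC/C=C/[C@H](CC)C/C(=C/C(O)(CC)C[C@@H](CC)/C=C/C(=O)OC)CC
F4 | step 13 | methyl (2E,4R,7E,10R,11E)-4,6,8,10-tetraethyl-6-hydroperoxytetradeca-2,7,11-trienoate, both C6 epimers | CC/C=C/[C@H](CC)C/C(=C/C(OO)(CC)C[C@@H](CC)/C=C/C(=O)OC)CC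
F5 | step 13 | methyl 2-[(3S,4R,6R)-6-[(1E,4R,5E)-2,4-diethylocta-1,5-dien-1-yl]-4,6-diethyl-1,2-dioxan-3-yl]acetate | CC/C=C/[C@H](CC)C/C(=C/[C@@]1(CC)C[C@@H](CC)[C@H](CC(=O)OC)OO1)CC
F6 | step 4 | (4S)-4-benzyl-3-[(2R)-4-bromo-2-ethylpent-4-enoyl]-1,3-oxazolidin-2-one | C=C(Br)C[C@@H](CC)C(=O)N1[C@@H](Cc2ccccc2)COC1=O
F7 | step 4 | (2R)-4-bromo-2-ethylpent-4-en-1-ol | C=C(Br)C[C@@H](CC)CO
F8 | step 7 | methyl (2Z,4R)-4-ethyl-6-methylideneoct-2-enoate | C=C(CC)C[C@@H](CC)/C=C\C(=O)OC
F9 | step 7 | methyl (2Z,4R)-4-ethyl-6-hydroperoxy-6-methoxyoct-2-enoate, both C6 epimers | CCC(OC)(OO)C[C@@H](CC)/C=C\C(=O)OC
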